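## Retrosynthetic overview

1. The target comes from one acid deprotection of a silyl ether and an acetonide. The C1 ketone and C2 carbinol come from β-face dihydroxylation of a C1=C2 alkene and oxidation. The C5 methyl comes from methylenation of a C5 ketone and β-face hydrogenation.
2. Rings A and B form together (bonds C3–C4 and C4a–C8a) in a catalyst-controlled intramolecular Diels–Alder reaction of a (Z)-ene-1,4-dione, unmasked from a 2,3,5-trisubstituted furan.
3. Key bond C1–C2 (a ring A bond): palladium-catalysed Negishi alkenyl–alkenyl coupling of an (R)-sec-butyl alkenyl iodide with an alkenylzinc reagent.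
4. Bond C5–C6 (a ring B bond): copper-catalysed opening of a Sharpless epoxy alcohol (sets C7) by a furyl Grignard reagent.
5. Building blocks: (R)-2-methylbutan-1-ol, 3-methylfuran-2-carbaldehyde, methyl 2-(bromomethyl)prop-2-enoate and ethynyl(trimethyl)silane.

Numbering: ring atoms are C1 (ketone), C2 (carbinol), C3 (sec-butyl carbon), C4 (quaternary), C4a and C8a (ring fusion), C5 (methyl carbon) and C7 (diol carbon). β is the face of the two ring-fusion hydrogens; α is the opposite face.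

Assumption: (R)-2-methylbutan-1-ol, 3-methylfuran-2-carbaldehyde and methyl 2-(bromomethyl)prop-2-enoate are taken as purchasable.

## Route

Step 1
Reactants: 1 (R)-2-methylbutan-1-ol
Product: 2 (R)-2-methylbutanal
Conditions: TEMPO (10 mol %), PhI(OAc)2, CH2Cl2, 0 → 25 °C; solution used directly
Reagents that add atoms: none
Why: Oxoammonium (TEMPO) oxidation of a primary alcohol is non-basic, so the chiral-pool stereocentre that becomes the sec-butyl centre is not epimerised.

Step 2
Reactants: 2 (R)-2-methylbutanal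
Product: 3 (3R)-1,1-dibromo-3-methylpent-1-ene
Conditions: CBr4, PPh3, CH2Cl2, 0 °C
Reagents that add atoms: carbon tetrabromide, BrC(Br)(Br)Br
Why: Corey–Fuchs dibromo-olefination (Wittig reaction of Ph3P=CBr2) leaves the adjacent stereocentre untouched at 0 °C.

Step 3
Reactants: 3 (3R)-1,1-dibromo-3-methylpent-1-ene
Product: 5 (4R)-4-methylhex-2-yne, via lithium acetylide 4 (not isolated)
Conditions: n-BuLi (2.1 equiv), THF, −78 → 0 °C; then MeI, −78 → 25 °C
Reagents that add atoms: iodomethane, CI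
Why: Second stage of the Corey–Fuchs sequence (Br/Li exchange, 1,2-shift) gives the lithium acetylide, which is C-methylated by MeI.

Step 4
Reactants: 5 (4R)-4-methylhex-2-yne
Product: 7 (2E,4R)-2-iodo-4-methylhex-2-ene, via alkenylzirconocene chloride 6 (not isolated)
Conditions: Cp2Zr(H)Cl (2 equiv), THF, 45 °C; then I2, 0 °C
Reagents that add atoms: iodine, II
Why: Syn hydrozirconation puts zirconium on the less hindered, methyl-bearing alkyne carbon (equilibration with excess reagent), and iodinolysis with retention gives the (E)-alkenyl iodide.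

Step 5
Reactants: 8 3-methylfuran-2-carbaldehyde
Product: 9 2-ethenyl-3-methylfuran
Conditions: Ph3PCH3Br, KOt-Bu, THF, 0 °C
Reagents that add atoms: methyltriphenylphosphonium bromide, C[P+](c1ccccc1)(c1ccccc1)c1ccccc1.[Br-]
Why: Wittig methylenation of an aromatic aldehyde with the non-stabilised ylide.

Step 6
Reactants: 9 2-ethenyl-3-methylfuran
Product: 11 2-(3-methylfuran-2-yl)ethan-1-ol, via alkylborane 10 (not isolated)
Conditions: 9-BBN, THF, 0 → 25 °C; then NaOH, H2O2, 0 °C
Reagents that add atoms: hydrogen peroxide, OO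
Why: Brown hydroboration–oxidation of the terminal vinyl group is anti-Markovnikov with 9-BBN and leaves the furan alone.

Step 7
Reactants: 11 2-(3-methylfuran-2-yl)ethan-1-ol
Product: 12 tert-butyldimethyl[2-(3-methylfuran-2-yl)ethoxy]silane
Conditions: TBSCl, imidazole, DMF, 25 °C
Reagents that add atoms: tert-butyl(chloro)dimethylsilane, CC(C)(C)[Si](C)(C)Cl
Why: Imidazole-promoted silylation masks the primary alcohol for the organometallic steps.

Step 8
Reactants: 13 methyl 2-(bromomethyl)prop-2-enoate, 14 ethynyl(trimethyl)silane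
Product: 15 methyl 2-methylidene-5-(trimethylsilyl)pent-4-ynoate
Conditions: CuI (10 mol %), K2CO3, Bu4NI (10 mol %), DMF, 25 °C
Reagents that add atoms: none
Why: Copper-catalysed alkynylation of a reactive allylic bromide (SN2 and SN2′ give the same 2-substituted allyl product) under weak base spares the C–Si bond.

Step 9
Reactants: 15 methyl 2-methylidene-5-(trimethylsilyl)pent-4-ynoate
Product: 16 2-methylidene-5-(trimethylsilyl)pent-4-yn-1-ol
Conditions: i-Bu2AlH (2.2 equiv), CH2Cl2, −78 °C; Rochelle salt work-up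
Reagents that add atoms: none
Why: 1,2-Reduction of the α-substituted acrylate by i-Bu2AlH at low temperature gives the 2-substituted allylic alcohol.

Step 10
Reactants: 16 2-methylidene-5-(trimethylsilyl)pent-4-yn-1-ol
Product: 17 {(2R)-2-[3-(trimethylsilyl)prop-2-yn-1-yl]oxiran-2-yl}methanol
Conditions: Ti(OiPr)4 (10 mol %), D-(−)-diisopropyl tartrate (12 mol %), t-BuOOH, 4 Å MS, CH2Cl2, −20 °C
Reagents that add atoms: tert-butyl hydroperoxide, CC(C)(C)OO
Why: Katsuki–Sharpless asymmetric epoxidation of a 2-substituted allylic alcohol sets C7, the D-(−)-tartrate giving the (R)-epoxide whose oxygen becomes the C7 hydroxyl.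

Step 11
Reactants: 12 tert-butyldimethyl[2-(3-methylfuran-2-yl)ethoxy]silane, 17 {(2R)-2-[3-(trimethylsilyl)prop-2-yn-1-yl]oxiran-2-yl}methanol
Product: 22 (2S)-2-{[5-(2-{[tert-butyl(dimethyl)silyl]oxy}ethyl)-4-methylfuran-2-yl]methyl}pent-4-yne-1,2-diol, via furyllithium 18 (not isolated), via furylmagnesium bromide 19 (not isolated), via epoxy alkoxide 20 (not isolated), via silylalkyne diol 21 (not isolated)
Conditions: 12: n-BuLi, THF, 0 → 25 °C, then MgBr2·OEt2; 17: i-PrMgCl, THF, −40 °C; combine, CuI (10 mol %), −30 → 0 °C; NH4Cl (aq); then K2CO3, MeOH, 25 °C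
Reagents that add atoms: none
Why: Lithiation at the only free furan α-position, transmetalation and copper-catalysed Grignard opening of the epoxide at its CH2 terminus form the C5–C6 bond without touching C7, and carbonate methanolysis then removes the alkyne silyl group.

Step 12
Reactants: 22 (2S)-2-{[5-(2-{[tert-butyl(dimethyl)silyl]oxy}ethyl)-4-methylfuran-2-yl]methyl}pent-4-yne-1,2-diol
Product: 23 tert-butyl(2-{5-[((4S)-2,2-dimethyl-4-(prop-2-yn-1-yl)-1,3-dioxolan-4-yl)methyl]-3-methylfuran-2-yl}ethoxy)dimethylsilane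
Conditions: Me2C(OMe)2, PPTS (cat.), CH2Cl2, 25 °C
Reagents that add atoms: 2,2-dimethoxypropane, COC(C)(C)OC
Why: Acid-catalysed transketalisation protects the tertiary/primary 1,2-diol as an acetonide before the organometallic and Lewis-acidic steps.

Step 13
Reactants: 23 tert-butyl(2-{5-[((4S)-2,2-dimethyl-4-(prop-2-yn-1-yl)-1,3-dioxolan-4-yl)methyl]-3-methylfuran-2-yl}ethoxy)dimethylsilane, 7 (2E,4R)-2-iodo-4-methylhex-2-ene
Product: 26 tert-butyl{2-[5-({(4S)-4-[(2E,4E,6R)-4,6-dimethylocta-2,4-dien-1-yl]-2,2-dimethyl-1,3-dioxolan-4-yl}methyl)-3-methylfuran-2-yl]ethoxy}dimethylsilane, via alkenylzirconocene chloride 24 (not isolated), via alkenylzinc chloride 25 (not isolated)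
Conditions: Cp2Zr(H)Cl, THF, 25 °C; ZnCl2; then 7, Pd(PPh3)4 (5 mol %), 25 °C
Reagents that add atoms: none
Why: Negishi alkenyl–alkenyl cross-coupling (syn hydrozirconation, Zr-to-Zn transmetalation, palladium-catalysed coupling with retention at both alkenes) forms the C1–C2 bond of the (E,E)-diene and joins the two halves.

Step 14
Reactants: 26 the furan–diene from step 13
Product: 27 (4Z)-1-{[tert-butyl(dimethyl)silyl]oxy}-7-{(4S)-4-[(2E,4E,6R)-4,6-dimethylocta-2,4-dien-1-yl]-2,2-dimethyl-1,3-dioxolan-4-yl}-4-methylhept-4-ene-3,6-dione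
Conditions: NBS (1.05 equiv), NaHCO3, acetone/H2O (10:1), −20 °C, dark; cold work-up, used at once
Reagents that add atoms: water, O
Why: Electrophilic bromination and hydrolytic ring opening of the electron-rich trialkylfuran (Achmatowicz-type furan oxidation) outpaces attack on the diene and gives the enedione with the cis geometry inherited from the ring.

Step 15
Reactants: 27 the (Z)-enedione from step 14
Product: 28 cis-fused adduct: 3α-[(2R)-butan-2-yl]-4α-[3-(tert-butyldimethylsilyloxy)propanoyl]-2,4β-dimethyl-4aβ,8aβ-H-octal-1-en-5-one, C7 spiro-fused to a 2,2-dimethyl-1,3-dioxolane (O on C7 β, CH2O α)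
Conditions: 1-(2-methylphenyl)-3,3-diphenyltetrahydro-1H,3H-pyrrolo[1,2-c][1,3,2]oxazaborole protonated by HN(SO2CF3)2 (20 mol % each; catalyst enantiomer as required to give 28), CH2Cl2, −78 → −40 °C
Reagents that add atoms: none
Why: Proposed new method: enantioface-selective intramolecular Diels–Alder reaction of an acyclic (Z)-ene-1,4-dione under chiral oxazaborolidinium catalysis, in which boron binds the C5 carbonyl (its vinylic C4a–H can hydrogen-bond to the catalyst oxygen as in quinone complexes), both cis carbonyl groups are endo so the fusion is cis and the sec-butyl group, the acyl group, C5 and C8 all end up α with the C4 methyl β, and the catalyst aryl group blocks one dienophile face, helped by A(1,3) strain at the sec-butyl centre and only weakly opposed by the C7 acetonide, so that C3, C4, C4a and C8a are set relative to the resident centres; the closest known reactions are oxazaborolidinium-catalysed Diels–Alder reactions of quinones (cyclic cis-enediones) and of trienones in the intramolecular mode.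

Step 16
Reactants: 28 the cis-fused adduct from step 15
Product: 29 the 5-methylidene analogue of 28 (C5=CH2 in place of C5=O)
Conditions: Cp2TiMe2 (1.5 equiv), toluene, 65 °C, dark
Reagents that add atoms: dimethyltitanocene, C[Ti](C)(C1C=CC=C1)C1C=CC=C1
Why: Petasis (titanium carbene) methylenation is non-basic, so the epimerisable C4a centre survives, and it selects the ring ketone over the side-chain ketone shielded by the quaternary C4.

Step 17
Reactants: 29 the 5-methylidene compound from step 16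
Product: 30 the 5α-methyl compound (5β-H), otherwise as 29
Conditions: H2 (1 atm), RhCl(PPh3)3 (10 mol %), benzene/EtOH, 25 °C
Reagents that add atoms: none
Why: Homogeneous hydrogenation with RhCl(PPh3)3 reduces the 1,1-disubstituted exocyclic alkene but not the hindered trisubstituted C1=C2 alkene, and hydrogen adds to the β face, anti to the axial C4 substituent on C4a, placing the C5 methyl α.

Step 18
Reactants: 30 the 5α-methyl compound from step 17
Product: 31 the 1β,2β-diol (2α-methyl), otherwise as 30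
Conditions: OsO4 (5 mol %), NMO, MeSO2NH2, acetone/H2O, 25 °C
Reagents that add atoms: N-methylmorpholine N-oxide, C[N+]1([O-])CCOCC1; water, O
Why: Upjohn syn-dihydroxylation occurs from the β face, away from the α sec-butyl group at C3 and the α ring B carbon on C8a, and sets C2 (OH β, methyl α).

Step 19
Reactants: 31 the 1β,2β-diol from step 18
Product: 32 the protected target: 1-ketone, 2β-OH, side-chain OTBS, C7 acetonide
Conditions: Dess–Martin periodinane, NaHCO3, CH2Cl2, 0 °C
Reagents that add atoms: none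
Why: Dess–Martin oxidation of the secondary C1 alcohol next to the tertiary one gives the α-ketol under buffered, non-basic conditions that do not epimerise C8a.

Step 20
Reactants: 32 the protected target from step 19
Product: 33 (2S,3R,4R,4aR,5R,7R,8aS)-3-[(2R)-butan-2-yl]-2,7-dihydroxy-7-(hydroxymethyl)-4-(3-hydroxypropanoyl)-2,4,5-trimethyloctahydronaphthalen-1(2H)-one
Conditions: 1 M HCl, THF, 0 → 25 °C
Reagents that add atoms: none
Why: Mild aqueous acid hydrolyses the acetonide and the primary silyl ether in one operation without enolising the C1 ketone or dehydrating the β-hydroxy ketone.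

## Compound list

1 | (R)-2-methylbutan-1-ol | CC[C@@H](C)CO | starting material
2 | (R)-2-methylbutanal | CC[C@@H](C)C=O | intermediate
3 | (3R)-1,1-dibromo-3-methylpent-1-ene | CC[C@@H](C)C=C(Br)Br | intermediate
4 | lithium (3R)-3-methylpent-1-yn-1-ide | CC[C@@H](C)C#C[Li] | intermediate
5 | (4R)-4-methylhex-2-yne | CC[C@@H](C)C#CC | intermediate
6 | chloro[(2E,4R)-4-methylhex-2-en-2-yl]zirconocene | CC[C@@H](C)/C=C(C)/[Zr](Cl)(C1C=CC=C1)C1C=CC=C1 | intermediate
7 | (2E,4R)-2-iodo-4-methylhex-2-ene | CC[C@@H](C)/C=C(C)/I | intermediate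
8 | 3-methylfuran-2-carbaldehyde | Cc1ccoc1C=O | starting material
9 | 2-ethenyl-3-methylfuran | Cc1ccoc1C=C | intermediate
10 | 9-[2-(3-methylfuran-2-yl)ethyl]-9-borabicyclo[3.3.1]nonane | Cc1ccoc1CCB1C2CCCC1CCC2 | intermediate
11 | 2-(3-methylfuran-2-yl)ethan-1-ol | Cc1ccoc1CCO | intermediate
12 | tert-butyldimethyl[2-(3-methylfuran-2-yl)ethoxy]silane | Cc1ccoc1CCO[Si](C)(C)C(C)(C)C | intermediate
13 | methyl 2-(bromomethyl)prop-2-enoate | C=C(CBr)C(=O)OC | starting material
14 | ethynyl(trimethyl)silane | C#C[Si](C)(C)C | starting material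
15 | methyl 2-methylidene-5-(trimethylsilyl)pent-4-ynoate | C=C(CC#C[Si](C)(C)C)C(=O)OC | intermediate
16 | 2-methylidene-5-(trimethylsilyl)pent-4-yn-1-ol | C=C(CO)CC#C[Si](C)(C)C | intermediate
17 | {(2R)-2-[3-(trimethylsilyl)prop-2-yn-1-yl]oxiran-2-yl}methanol | C1[C@](O1)(CO)CC#C[Si](C)(C)C | intermediate
18 | [5-(2-{[tert-butyl(dimethyl)silyl]oxy}ethyl)-4-methylfuran-2-yl]lithium | Cc1cc([Li])oc1CCO[Si](C)(C)C(C)(C)C | intermediate
19 | bromo[5-(2-{[tert-butyl(dimethyl)silyl]oxy}ethyl)-4-methylfuran-2-yl]magnesium | Cc1cc([Mg]Br)oc1CCO[Si](C)(C)C(C)(C)C | intermediate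
20 | chloromagnesium alkoxide of 17 | C1[C@](O1)(CO[Mg]Cl)CC#C[Si](C)(C)C | intermediate
21 | (2S)-2-{[5-(2-{[tert-butyl(dimethyl)silyl]oxy}ethyl)-4-methylfuran-2-yl]methyl}-5-(trimethylsilyl)pent-4-yne-1,2-diol | Cc1cc(C[C@](O)(CO)CC#C[Si](C)(C)C)oc1CCO[Si](C)(C)C(C)(C)C | intermediate
22 | (2S)-2-{[5-(2-{[tert-butyl(dimethyl)silyl]oxy}ethyl)-4-methylfuran-2-yl]methyl}pent-4-yne-1,2-diol | Cc1cc(C[C@](O)(CO)CC#C)oc1CCO[Si](C)(C)C(C)(C)C | intermediate
23 | tert-butyl(2-{5-[((4S)-2,2-dimethyl-4-(prop-2-yn-1-yl)-1,3-dioxolan-4-yl)methyl]-3-methylfuran-2-yl}ethoxy)dimethylsilane | Cc1cc(C[C@@]2(CC#C)COC(C)(C)O2)oc1CCO[Si](C)(C)C(C)(C)C | intermediate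
24 | (E)-alkenylzirconocene chloride from 23 (Cp2ZrCl on the terminal alkene carbon) | Cl[Zr](C1C=CC=C1)(C1C=CC=C1)/C=C/C[C@]1(Cc2cc(C)c(CCO[Si](C)(C)C(C)(C)C)o2)COC(C)(C)O1 | intermediate
25 | (E)-alkenylzinc chloride from 24 | Cl[Zn]/C=C/C[C@]1(Cc2cc(C)c(CCO[Si](C)(C)C(C)(C)C)o2)COC(C)(C)O1 | intermediate
26 | tert-butyl{2-[5-({(4S)-4-[(2E,4E,6R)-4,6-dimethylocta-2,4-dien-1-yl]-2,2-dimethyl-1,3-dioxolan-4-yl}methyl)-3-methylfuran-2-yl]ethoxy}dimethylsilane | CC[C@@H](C)/C=C(C)/C=C/C[C@]1(Cc2cc(C)c(CCO[Si](C)(C)C(C)(C)C)o2)COC(C)(C)O1 | intermediate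
27 | (4Z)-1-{[tert-butyl(dimethyl)silyl]oxy}-7-{(4S)-4-[(2E,4E,6R)-4,6-dimethylocta-2,4-dien-1-yl]-2,2-dimethyl-1,3-dioxolan-4-yl}-4-methylhept-4-ene-3,6-dione | CC[C@@H](C)/C=C(C)/C=C/C[C@]1(CC(=O)/C=C(C)\C(=O)CCO[Si](C)(C)C(C)(C)C)COC(C)(C)O1 | intermediate
28 | cis-fused octal-1-en-5-one: 3α-[(2R)-butan-2-yl], 4α-[3-(TBS-oxy)propanoyl], 2,4β-dimethyl, 4aβ-H, 8aβ-H, C7 spiro-acetonide (O on C7 β, CH2O α) | CC[C@@H](C)[C@@H]1[C@](C)(C(=O)CCO[Si](C)(C)C(C)(C)C)[C@@H]2C(=O)C[C@]3(COC(C)(C)O3)C[C@@H]2C=C1C | intermediate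
29 | 5-methylidene analogue of 28 | CC[C@@H](C)[C@@H]1[C@](C)(C(=O)CCO[Si](C)(C)C(C)(C)C)[C@@H]2C(=C)C[C@]3(COC(C)(C)O3)C[C@@H]2C=C1C | intermediate
30 | 5α-methyl (5β-H) compound from 29 | CC[C@@H](C)[C@@H]1[C@](C)(C(=O)CCO[Si](C)(C)C(C)(C)C)[C@@H]2[C@H](C)C[C@]3(COC(C)(C)O3)C[C@@H]2C=C1C | intermediate
31 | 1β,2β-diol (2α-methyl) from 30 | CC[C@@H](C)[C@@H]1[C@](C)(C(=O)CCO[Si](C)(C)C(C)(C)C)[C@@H]2[C@H](C)C[C@]3(COC(C)(C)O3)C[C@@H]2[C@@H](O)[C@@]1(C)O | intermediate
32 | protected target: 1-ketone, 2β-OH, side-chain OTBS, C7 acetonide | CC[C@@H](C)[C@@H]1[C@](C)(C(=O)CCO[Si](C)(C)C(C)(C)C)[C@@H]2[C@H](C)C[C@]3(COC(C)(C)O3)C[C@@H]2C(=O)[C@@]1(C)O | intermediate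
33 | (2S,3R,4R,4aR,5R,7R,8aS)-3-[(2R)-butan-2-yl]-2,7-dihydroxy-7-(hydroxymethyl)-4-(3-hydroxypropanoyl)-2,4,5-trimethyloctahydronaphthalen-1(2H)-one | CC[C@@H](C)[C@@H]1[C@](C)(C(=O)CCO)[C@@H]2[C@H](C)C[C@](O)(CO)C[C@@H]2C(=O)[C@@]1(C)O | target

## Step count

Total: 20 steps. Longest linear sequence: 13 steps (steps 8–10 or 5–7, then 11–20); the alkenyl iodide branch (steps 1–4) joins at step 13.

## Steps most likely to fail

**Step 14 (furan unmasking in the presence of the diene).** NBS may attack the electron-rich diene, or 27 may cyclise without control before the catalyst is added. The fallback sets out from 23 and returns at 27, and oxidises the furan before the diene exists. Alkyne 23 is treated with Br2, MeOH, Na2CO3 at −40 °C (Clauson-Kaas oxidation) to give the 2,5-dimethoxy-2,5-dihydrofuran F1 (mixture of ketal epimers). Hydrozirconation gives the alkenylzirconocene chloride F2, ZnCl2 gives the alkenylzinc chloride F3, and Negishi coupling with 7 gives the dienyl bis-ketal F4. PPTS in acetone/H2O at 0 °C then releases the (Z)-enedione 27 with no oxidant ever in contact with the diene.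

**Step 15 (the proposed new cycloaddition).** The catalyst may not override the substrate or may not bind the hindered enedione. The fallback uses known tether control and sets out from 16 and returns at 28. Alcohol 16 is epoxidised with Ti(OiPr)4, L-(+)-diisopropyl tartrate and t-BuOOH to the (S)-epoxy alcohol F5. As in step 11, its chloromagnesium alkoxide F6 is opened by 19 to the silylalkyne diol F7 and desilylated to the C7-epimeric diol F8. Acetonide formation gives the epimeric acetonide F9. Hydrozirconation (alkenylzirconocene chloride F10), transmetalation (alkenylzinc chloride F11) and coupling with 7 give the epimeric furan–diene F12, and NBS gives the epimeric enedione F13. In this series the C7 oxygen can sit axial in the tether and chelate magnesium with the C5 carbonyl (MgBr2·OEt2, CH2Cl2, −20 °C). This reinforces the A(1,3) bias of the sec-butyl centre, so substrate control gives the C7-epimeric adduct F14 with the ring configuration of 28. C7 is then inverted: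
- CuCl2·2H2O in MeCN cleaves the acetonide to the 7α-hydroxy diol F15.
- PPh3 and DIAD (Mitsunobu cyclodehydration) close the spiro-epoxide F16 with retention.
- HClO4 (cat.) in THF/H2O opens it at the tertiary carbon with inversion to the 7β-hydroxy diol F17.
- Me2C(OMe)2 and PPTS give 28.

**Step 17 (chemo- and face-selective hydrogenation that sets C5).** The fallback sets out from 29 and returns at 30 and makes no new compound. It replaces kinetic face selection on a metal catalyst with hydrogen-atom-transfer hydrogenation (Mn(dpm)3 cat., PhSiH3, t-BuOOH, i-PrOH, 25 °C). The 1,1-disubstituted alkene is the preferred hydrogen-atom acceptor, and the planar tertiary C5 radical is quenched axially to give the thermodynamically preferred equatorial (α) methyl.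

## Further compounds

F1 | step 14 | tert-butyl(2-{5-[((4S)-2,2-dimethyl-4-(prop-2-yn-1-yl)-1,3-dioxolan-4-yl)methyl]-2,5-dimethoxy-3-methyl-2,5-dihydrofuran-2-yl}ethoxy)dimethylsilane (ketal epimers) | COC1(CCO[Si](C)(C)C(C)(C)C)OC(C[C@@]2(CC#C)COC(C)(C)O2)(OC)C=C1C
F2 | step 14 | (E)-alkenylzirconocene chloride from F1 | Cl[Zr](C1C=CC=C1)(C1C=CC=C1)/C=C/C[C@]1(CC2(OC)OC(CCO[Si](C)(C)C(C)(C)C)(OC)C(C)=C2)COC(C)(C)O1
F3 | step 14 | (E)-alkenylzinc chloride from F2 | Cl[Zn]/C=C/C[C@]1(CC2(OC)OC(CCO[Si](C)(C)C(C)(C)C)(OC)C(C)=C2)COC(C)(C)O1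
F4 | step 14 | dienyl 2,5-dimethoxy-2,5-dihydrofuran (bis-ketal of 27) | CC[C@@H](C)/C=C(C)/C=C/C[C@]1(CC2(OC)OC(CCO[Si](C)(C)C(C)(C)C)(OC)C(C)=C2)COC(C)(C)O1
F5 | step 15 | {(2S)-2-[3-(trimethylsilyl)prop-2-yn-1-yl]oxiran-2-yl}methanol | C1[C@@](O1)(CO)CC#C[Si](C)(C)C
F6 | step 15 | chloromagnesium alkoxide of F5 | C1[C@@](O1)(CO[Mg]Cl)CC#C[Si](C)(C)C
F7 | step 15 | (2R)-2-{[5-(2-{[tert-butyl(dimethyl)silyl]oxy}ethyl)-4-methylfuran-2-yl]methyl}-5-(trimethylsilyl)pent-4-yne-1,2-diol | Cc1cc(C[C@@](O)(CO)CC#C[Si](C)(C)C)oc1CCO[Si](C)(C)C(C)(C)C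
F8 | step 15 | (2R)-2-{[5-(2-{[tert-butyl(dimethyl)silyl]oxy}ethyl)-4-methylfuran-2-yl]methyl}pent-4-yne-1,2-diol | Cc1cc(C[C@@](O)(CO)CC#C)oc1CCO[Si](C)(C)C(C)(C)C
F9 | step 15 | (4R)-dioxolane, C7 epimer of 23 | Cc1cc(C[C@]2(CC#C)COC(C)(C)O2)oc1CCO[Si](C)(C)C(C)(C)C
F10 | step 15 | (E)-alkenylzirconocene chloride from F9 | Cl[Zr](C1C=CC=C1)(C1C=CC=C1)/C=C/C[C@@]1(Cc2cc(C)c(CCO[Si](C)(C)C(C)(C)C)o2)COC(C)(C)O1
F11 | step 15 | (E)-alkenylzinc chloride from F10 | Cl[Zn]/C=C/C[C@@]1(Cc2cc(C)c(CCO[Si](C)(C)C(C)(C)C)o2)COC(C)(C)O1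
F12 | step 15 | C7 epimer of 26 | CC[C@@H](C)/C=C(C)/C=C/C[C@@]1(Cc2cc(C)c(CCO[Si](C)(C)C(C)(C)C)o2)COC(C)(C)O1
F13 | step 15 | C7 epimer of 27 | CC[C@@H](C)/C=C(C)/C=C/C[C@@]1(CC(=O)/C=C(C)\C(=O)CCO[Si](C)(C)C(C)(C)C)COC(C)(C)O1
F14 | step 15 | C7 epimer of 28 (O on C7 α, CH2O β) | CC[C@@H](C)[C@@H]1[C@](C)(C(=O)CCO[Si](C)(C)C(C)(C)C)[C@@H]2C(=O)C[C@@]3(COC(C)(C)O3)C[C@@H]2C=C1C
F15 | step 15 | 7α-hydroxy-7β-(hydroxymethyl) diol from F14 | CC[C@@H](C)[C@@H]1[C@](C)(C(=O)CCO[Si](C)(C)C(C)(C)C)[C@@H]2C(=O)C[C@@](O)(CO)C[C@@H]2C=C1C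
F16 | step 15 | C7 spiro-epoxide (oxirane O on C7 α) | CC[C@@H](C)[C@@H]1[C@](C)(C(=O)CCO[Si](C)(C)C(C)(C)C)[C@@H]2C(=O)C[C@@]3(CO3)C[C@@H]2C=C1C
F17 | step 15 | 7β-hydroxy-7α-(hydroxymethyl) diol (28 without the acetonide) | CC[C@@H](C)[C@@H]1[C@](C)(C(=O)CCO[Si](C)(C)C(C)(C)C)[C@@H]2C(=O)C[C@](O)(CO)C[C@@H]2C=C1C
F0 | step 17 | none | none
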